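**Retrosynthetic overview**
1. Both benzene rings are bought as phenols, so no ring is formed in the route; the last disconnection is the palmitate C(=O)–OCH2 bond.
2. The strategy rests on ring B (the methyl benzoate ring): the ester-bearing carbon C1′ sits between C2′ (diaryl ether oxygen) and C6′ (OH), with CH3 at C4′. This O–C(CO2Me)–O triad is what a 3-oxygenated benzyne gives when a nucleophile enters at its distal carbon and an electrophile at the carbon beside oxygen.
3. Key disconnection: the ring-B C2′–O(ring A) and C1′–CO2Me bonds are cut together, giving aryne precursor 9, the doubly ortho-substituted ring-A phenol 16 and CO2.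
4. Silyl triflate 9 comes from orcinol (mono-MOM, carbamate, directed ortho-silylation, carbamate-to-triflate). Phenol 16 comes from 2-hydroxy-4-methoxybenzaldehyde (MOM, Dakin-type oxidation, ortho-formylation, reduction, silylation), which fixes the ring-A pattern without differentiating a catechol.
5. After the coupling, acid removes both MOM groups and the silyl ether, and a Mitsunobu esterification places the palmitate on the benzylic oxygen only.

Key step: step 10

Remark: the target has no stereogenic element, so "single enantiomer" is read as the achiral compound itself and no stereocontrol is needed.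

**Route**

Step 1
Reactants: 1 orcinol
Product: 2 3-(methoxymethoxy)-5-methylphenol
Conditions: NaH (1.0 equiv), MOMCl (1.0 equiv), DMF, 0 °C → rt; chromatography, recovered 1 recycled
Reagents that add atoms: chloromethyl methyl ether, COCCl
Why: Williamson O-alkylation of the monophenoxide; the two hydroxyls of 1 are equivalent, so only the mono/bis distribution has to be managed by stoichiometry and separation.

Step 2
Reactants: 2 3-(methoxymethoxy)-5-methylphenol
Product: 3 3-(methoxymethoxy)-5-methylphenyl N-isopropylcarbamate
Conditions: i-PrNCO, Et3N (cat.), CH2Cl2, rt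
Reagents that add atoms: isopropyl isocyanate, CC(C)N=C=O
Why: base-catalysed addition of the phenol to the isocyanate should give the N-monoalkyl carbamate, a directing group for ortho-metalation that can later be removed under mild base.

Step 3
Reactants: 3 3-(methoxymethoxy)-5-methylphenyl N-isopropylcarbamate
Product: 7 3-(methoxymethoxy)-5-methyl-2-(trimethylsilyl)phenyl N-isopropylcarbamate, via N-TBS carbamate 4 (not isolated), via 2-lithio N-TBS carbamate 5 (not isolated), via 2-TMS N-TBS carbamate 6 (not isolated)
Conditions: TBSOTf (1.05 equiv), TMEDA, Et2O, 0 °C → rt; then TMEDA, n-BuLi (2 equiv), −78 °C; TMSCl, −78 °C → rt; MeOH then 10% aq. citric acid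
Reagents that add atoms: chlorotrimethylsilane, C[Si](C)(C)Cl
Why: directed ortho-metalation of an in-situ N-silylated carbamate (Hoppe/Snieckus type), in which the C2–H flanked by the carbamate oxygen and the MOM-oxy group is the most acidic ring position, so lithiation and C-silylation should occur only there, and the labile N–Si bond is hydrolysed on mild work-up.

Step 4
Reactants: 7 3-(methoxymethoxy)-5-methyl-2-(trimethylsilyl)phenyl N-isopropylcarbamate
Product: 9 3-(methoxymethoxy)-5-methyl-2-(trimethylsilyl)phenyl trifluoromethanesulfonate, via 2-silylphenol 8 (not isolated)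
Conditions: Et2NH, DBU, MeCN, 40 °C; then PhNTf2, rt
Reagents that add atoms: N-phenylbis(trifluoromethanesulfonimide), O=S(=O)(N(c1ccccc1)S(=O)(=O)C(F)(F)F)C(F)(F)F
Why: E1cB loss of isopropyl isocyanate from the N–H carbamate (trapped by diethylamine) frees the hindered phenoxide, which is triflated in the same pot; these base-only conditions should leave the aryl–silicon bond and the MOM ether untouched.

Step 5
Reactants: 10 2-hydroxy-4-methoxybenzaldehyde
Product: 11 4-methoxy-2-(methoxymethoxy)benzaldehyde
Conditions: NaH, MOMCl, DMF, 0 °C → rt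
Reagents that add atoms: chloromethyl methyl ether, COCCl
Why: Williamson O-alkylation of the only phenol, deprotonated irreversibly so that its hydrogen bond to the aldehyde does not slow the reaction.

Step 6
Reactants: 11 4-methoxy-2-(methoxymethoxy)benzaldehyde
Product: 13 4-methoxy-2-(methoxymethoxy)phenol, via aryl formate 12 (not isolated)
Conditions: mCPBA, CH2Cl2, 0 °C → rt; then K2CO3 (cat.), MeOH, rt
Reagents that add atoms: 3-chloroperoxybenzoic acid, O=C(OO)c1cccc(Cl)c1
Why: Baeyer–Villiger (Dakin-type) oxidation, in which the ortho/para-dialkoxy aryl group migrates in preference to hydride, gives the formate, and methanolysis then releases the phenol.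

Step 7
Reactants: 13 4-methoxy-2-(methoxymethoxy)phenol
Product: 14 2-hydroxy-5-methoxy-3-(methoxymethoxy)benzaldehyde
Conditions: MgCl2, Et3N, (CH2O)n, MeCN, reflux
Reagents that add atoms: formaldehyde (as paraformaldehyde), C=O
Why: magnesium-mediated ortho-formylation of a phenol (Casnati–Skattebøl), which delivers formaldehyde only ortho to the phenoxide; the para carbon carries OMe and one ortho carbon carries the MOM-oxy group, so the single free ortho carbon is formylated, and a second formaldehyde oxidises the hydroxymethyl intermediate.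

Step 8
Reactants: 14 2-hydroxy-5-methoxy-3-(methoxymethoxy)benzaldehyde
Product: 15 2-(hydroxymethyl)-4-methoxy-6-(methoxymethoxy)phenol
Conditions: NaBH4, MeOH, 0 °C
Reagents that add atoms: none
Why: borohydride reduction of the aldehyde to the primary benzylic alcohol, with all ether groups inert.

Step 9
Reactants: 15 2-(hydroxymethyl)-4-methoxy-6-(methoxymethoxy)phenol
Product: 16 4-methoxy-2-(methoxymethoxy)-6-[(triisopropylsilyloxy)methyl]phenol
Conditions: TIPSCl (1.05 equiv), imidazole, DMF, 0 °C
Reagents that add atoms: chlorotriisopropylsilane, CC(C)[Si](Cl)(C(C)C)C(C)C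
Why: imidazole-promoted silylation with a bulky chlorosilane should take the unhindered primary alcohol well ahead of the phenol, which has substituents at both ortho positions.

Step 10
Reactants: 9 3-(methoxymethoxy)-5-methyl-2-(trimethylsilyl)phenyl trifluoromethanesulfonate; 16 4-methoxy-2-(methoxymethoxy)-6-[(triisopropylsilyloxy)methyl]phenol; 17 carbon dioxide
Product: 22 methyl 2-{4-methoxy-2-(methoxymethoxy)-6-[(triisopropylsilyloxy)methyl]phenoxy}-6-(methoxymethoxy)-4-methylbenzoate, via potassium phenoxide 18 (not isolated), via 3-(methoxymethoxy)-5-methylbenzyne 19 (not isolated), via aryl potassium adduct 20 (not isolated), via potassium carboxylate 21 (not isolated)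
Conditions: 16 (1.2 equiv), KH, THF, 0 °C → rt; then KF, 18-crown-6, CO2 (1 atm), slow addition of 9, 0 °C → rt; then MeI, DMF, rt
Reagents that add atoms: iodomethane, CI
Why: Proposed new method: fluoride attacks silicon in 9, triflate leaves and aryne 19 forms; the preformed, proton-free phenoxide 18 adds to the aryne carbon meta to the MOM-oxy group, the aryl anion 20 that results between the two oxygen-bearing carbons is captured by dissolved CO2 to give carboxylate 21, and iodomethane esterifies it in the same pot. The closest known reaction type is the three-component coupling of silyl-triflate-derived arynes with amines and CO2 to give anthranilic acids, together with the established regioselective O-arylation of phenols by 3-alkoxyarynes; the new element is pairing an anionic oxygen nucleophile with CO2. No ring is closed and no stereocentre is formed; one C–O bond and one C–C bond are made on adjacent ring-B carbons. Regioselectivity is needed and is secured by the inductive effect and ring distortion of the 3-alkoxy group, which make the distal aryne carbon the electrophilic one and place the carbanion beside oxygen. Carboxylation must also outrun protonation, which is secured by excluding every O–H or N–H acid (KH deprotonation, THF in place of MeCN, crown-ether-solubilised KF) and by a CO2-saturated solution. An aryne accepts even a phenoxide with two ortho substituents, and slow addition of 9 to excess 18 keeps the aryne concentration low so that carboxylate 21 is not arylated further.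

Step 11
Reactants: 22 methyl 2-{4-methoxy-2-(methoxymethoxy)-6-[(triisopropylsilyloxy)methyl]phenoxy}-6-(methoxymethoxy)-4-methylbenzoate
Product: 23 methyl 2-hydroxy-6-[2-hydroxy-6-(hydroxymethyl)-4-methoxyphenoxy]-4-methylbenzoate
Conditions: HCl (2 M in MeOH), rt → 40 °C
Reagents that add atoms: none
Why: acid-catalysed acetal exchange removes both aryl MOM ethers (methanol scavenges the methoxymethyl cation) and methanolysis cleaves the primary silyl ether, while methanol as solvent keeps the methyl ester intact and disfavours closure to the eight-membered lactone.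

Step 12
Reactants: 23 methyl 2-hydroxy-6-[2-hydroxy-6-(hydroxymethyl)-4-methoxyphenoxy]-4-methylbenzoate; 24 palmitic acid
Product: 25 betaethrin E (methyl 2-{2-[(hexadecanoyloxy)methyl]-6-hydroxy-4-methoxyphenoxy}-6-hydroxy-4-methylbenzoate)
Conditions: PPh3, DIAD, THF, 0 °C → rt
Reagents that add atoms: none
Why: Mitsunobu esterification, in which only the primary benzylic alcohol can be activated as an oxyphosphonium leaving group and the carboxylic acid is the most acidic pronucleophile, so no acylating agent is ever present and the two phenols should remain free.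

**Compound list**
1 | orcinol (5-methylbenzene-1,3-diol) | Cc1cc(O)cc(O)c1 | starting material
2 | 3-(methoxymethoxy)-5-methylphenol | COCOc1cc(C)cc(O)c1 | intermediate
3 | 3-(methoxymethoxy)-5-methylphenyl N-isopropylcarbamate | COCOc1cc(C)cc(OC(=O)NC(C)C)c1 | intermediate
4 | 3-(methoxymethoxy)-5-methylphenyl N-(tert-butyldimethylsilyl)-N-isopropylcarbamate | COCOc1cc(C)cc(OC(=O)N(C(C)C)[Si](C)(C)C(C)(C)C)c1 | intermediate
5 | 2-lithio-3-(methoxymethoxy)-5-methylphenyl N-(tert-butyldimethylsilyl)-N-isopropylcarbamate | COCOc1cc(C)cc(OC(=O)N(C(C)C)[Si](C)(C)C(C)(C)C)c1[Li] | intermediate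
6 | 3-(methoxymethoxy)-5-methyl-2-(trimethylsilyl)phenyl N-(tert-butyldimethylsilyl)-N-isopropylcarbamate | COCOc1cc(C)cc(OC(=O)N(C(C)C)[Si](C)(C)C(C)(C)C)c1[Si](C)(C)C | intermediate
7 | 3-(methoxymethoxy)-5-methyl-2-(trimethylsilyl)phenyl N-isopropylcarbamate | COCOc1cc(C)cc(OC(=O)NC(C)C)c1[Si](C)(C)C | intermediate
8 | 3-(methoxymethoxy)-5-methyl-2-(trimethylsilyl)phenol | COCOc1cc(C)cc(O)c1[Si](C)(C)C | intermediate
9 | 3-(methoxymethoxy)-5-methyl-2-(trimethylsilyl)phenyl trifluoromethanesulfonate | COCOc1cc(C)cc(OS(=O)(=O)C(F)(F)F)c1[Si](C)(C)C | intermediate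
10 | 2-hydroxy-4-methoxybenzaldehyde | COc1ccc(C=O)c(O)c1 | starting material
11 | 4-methoxy-2-(methoxymethoxy)benzaldehyde | COCOc1cc(OC)ccc1C=O | intermediate
12 | 4-methoxy-2-(methoxymethoxy)phenyl formate | COCOc1cc(OC)ccc1OC=O | intermediate
13 | 4-methoxy-2-(methoxymethoxy)phenol | COCOc1cc(OC)ccc1O | intermediate
14 | 2-hydroxy-5-methoxy-3-(methoxymethoxy)benzaldehyde | COCOc1cc(OC)cc(C=O)c1O | intermediate
15 | 2-(hydroxymethyl)-4-methoxy-6-(methoxymethoxy)phenol | COCOc1cc(OC)cc(CO)c1O | intermediate
16 | 4-methoxy-2-(methoxymethoxy)-6-[(triisopropylsilyloxy)methyl]phenol | COCOc1cc(OC)cc(CO[Si](C(C)C)(C(C)C)C(C)C)c1O | intermediate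
17 | carbon dioxide | O=C=O | starting material
18 | potassium 4-methoxy-2-(methoxymethoxy)-6-[(triisopropylsilyloxy)methyl]phenoxide | COCOc1cc(OC)cc(CO[Si](C(C)C)(C(C)C)C(C)C)c1[O-].[K+] | intermediate
19 | 3-(methoxymethoxy)-5-methylbenzyne | COCOC1=CC(C)=CC#C1 | intermediate
20 | aryl potassium adduct of 18 and 19 (carbanion at ring-B C1′, between the MOM-oxy and aryloxy carbons) | COCOc1cc(C)cc(Oc2c(CO[Si](C(C)C)(C(C)C)C(C)C)cc(OC)cc2OCOC)[c-]1.[K+] | intermediate
21 | potassium 2-{4-methoxy-2-(methoxymethoxy)-6-[(triisopropylsilyloxy)methyl]phenoxy}-6-(methoxymethoxy)-4-methylbenzoate | [K+].[O-]C(=O)c1c(OCOC)cc(C)cc1Oc1c(CO[Si](C(C)C)(C(C)C)C(C)C)cc(OC)cc1OCOC | intermediate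
22 | methyl 2-{4-methoxy-2-(methoxymethoxy)-6-[(triisopropylsilyloxy)methyl]phenoxy}-6-(methoxymethoxy)-4-methylbenzoate | COC(=O)c1c(OCOC)cc(C)cc1Oc1c(CO[Si](C(C)C)(C(C)C)C(C)C)cc(OC)cc1OCOC | intermediate
23 | methyl 2-hydroxy-6-[2-hydroxy-6-(hydroxymethyl)-4-methoxyphenoxy]-4-methylbenzoate | COC(=O)c1c(O)cc(C)cc1Oc1c(CO)cc(OC)cc1O | intermediate
24 | palmitic acid (hexadecanoic acid) | CCCCCCCCCCCCCCCC(=O)O | starting material
25 | betaethrin E | CCCCCCCCCCCCCCCC(=O)OCc1cc(OC)cc(O)c1Oc1cc(C)cc(O)c1C(=O)OC | target

**Totals**
Total step count: 12 (steps 1–4 make 9, steps 5–9 make 16, steps 10–12 finish the route).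
Longest linear sequence: 8 steps (steps 5–12, from 2-hydroxy-4-methoxybenzaldehyde).

**Steps most likely to fail**

Step 10 (Proposed new method). The aryl anion may be protonated before it meets CO2, either by trace proton sources or by intramolecular proton transfer from the benzylic CH2, which would give the non-carboxylated diaryl ether. The phenoxide may also be held back as its carbonate and add slowly, or the product carboxylate may be arylated by further aryne. The fallback uses known chemistry only, sets out from phenol 16 and returns at ester 22. Purchased 3-fluoro-5-methylphenol F1 is protected (NaH, MOMCl, DMF) to 1-fluoro-3-(methoxymethoxy)-5-methylbenzene F2. Lithiation at the carbon between fluorine and the MOM-oxy group (n-BuLi, THF, −78 °C) and a DMF quench give 2-fluoro-6-(methoxymethoxy)-4-methylbenzaldehyde F3. Nucleophilic aromatic substitution of the ortho-formyl-activated fluoride by 16 (K2CO3, DMF, 90 °C) gives 2-{4-methoxy-2-(methoxymethoxy)-6-[(triisopropylsilyloxy)methyl]phenoxy}-6-(methoxymethoxy)-4-methylbenzaldehyde F4. Pinnick oxidation (NaClO2, NaH2PO4, 2-methyl-2-butene, t-BuOH/H2O) gives 2-{4-methoxy-2-(methoxymethoxy)-6-[(triisopropylsilyloxy)methyl]phenoxy}-6-(methoxymethoxy)-4-methylbenzoic acid F5, and MeI/K2CO3 in DMF gives 22.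

Step 12. Chemoselectivity may be lost if a phenol competes with the carboxylate as nucleophile toward the activated benzylic carbon (O-benzylation, oligomers), or the hindered benzylic alcohol may be activated slowly. The fallback sets out from 22 and returns at target 25, with the ester installed before any phenol is free. Buffered desilylation (TBAF, AcOH, THF) gives methyl 2-[2-(hydroxymethyl)-4-methoxy-6-(methoxymethoxy)phenoxy]-6-(methoxymethoxy)-4-methylbenzoate F6. Steglich esterification with palmitic acid 24 (EDC, DMAP, CH2Cl2) gives methyl 2-{2-[(hexadecanoyloxy)methyl]-4-methoxy-6-(methoxymethoxy)phenoxy}-6-(methoxymethoxy)-4-methylbenzoate F7. Both aryl MOM ethers are then removed without an alcohol solvent (ZnBr2, n-PrSH, CH2Cl2, rt), so the palmitate cannot transesterify, giving 25.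

Step 3. The silyl triflate used for N-protection may cleave the MOM ether, lithiation may be incomplete, or the electron-rich aryl–silicon bond may be protonated off during work-up. The fallback sets out from 2 and returns at 9, using a tertiary carbamate that needs no N-silylation. Carbamoylation (Et2NCOCl, K2CO3, MeCN, reflux) gives 3-(methoxymethoxy)-5-methylphenyl N,N-diethylcarbamate F8. Directed ortho-metalation (s-BuLi, TMEDA, THF, −78 °C; TMSCl) gives 3-(methoxymethoxy)-5-methyl-2-(trimethylsilyl)phenyl N,N-diethylcarbamate F9. Reductive carbamate cleavage with the Schwartz reagent (Cp2Zr(H)Cl, THF, rt) gives phenol 8, which is triflated (PhNTf2, DBU, MeCN) to 9.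

**Further compounds**
F1 | step 10 | 3-fluoro-5-methylphenol (purchased starting material of the fallback) | Cc1cc(O)cc(F)c1
F2 | step 10 | 1-fluoro-3-(methoxymethoxy)-5-methylbenzene | COCOc1cc(C)cc(F)c1
F3 | step 10 | 2-fluoro-6-(methoxymethoxy)-4-methylbenzaldehyde | COCOc1cc(C)cc(F)c1C=O
F4 | step 10 | 2-{4-methoxy-2-(methoxymethoxy)-6-[(triisopropylsilyloxy)methyl]phenoxy}-6-(methoxymethoxy)-4-methylbenzaldehyde | O=Cc1c(OCOC)cc(C)cc1Oc1c(CO[Si](C(C)C)(C(C)C)C(C)C)cc(OC)cc1OCOC
F5 | step 10 | 2-{4-methoxy-2-(methoxymethoxy)-6-[(triisopropylsilyloxy)methyl]phenoxy}-6-(methoxymethoxy)-4-methylbenzoic acid | OC(=O)c1c(OCOC)cc(C)cc1Oc1c(CO[Si](C(C)C)(C(C)C)C(C)C)cc(OC)cc1OCOC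
F6 | step 12 | methyl 2-[2-(hydroxymethyl)-4-methoxy-6-(methoxymethoxy)phenoxy]-6-(methoxymethoxy)-4-methylbenzoate | COC(=O)c1c(OCOC)cc(C)cc1Oc1c(CO)cc(OC)cc1OCOC
F7 | step 12 | methyl 2-{2-[(hexadecanoyloxy)methyl]-4-methoxy-6-(methoxymethoxy)phenoxy}-6-(methoxymethoxy)-4-methylbenzoate | CCCCCCCCCCCCCCCC(=O)OCc1cc(OC)cc(OCOC)c1Oc1cc(C)cc(OCOC)c1C(=O)OC
F8 | step 3 | 3-(methoxymethoxy)-5-methylphenyl N,N-diethylcarbamate | CCN(CC)C(=O)Oc1cc(C)cc(OCOC)c1
F9 | step 3 | 3-(methoxymethoxy)-5-methyl-2-(trimethylsilyl)phenyl N,N-diethylcarbamate | CCN(CC)C(=O)Oc1cc(C)cc(OCOC)c1[Si](C)(C)C
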